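Winter differs from dusk in temperature, and its step from single product to double product runs slower than dusk's, at 0.0597 of the constant given.

    starting material + double product ⇌ idle adduct, settled at all times (K1 = 1.2 L mol⁻¹, ΔH1 = −36.0 kJ mol⁻¹)
    reagent + tris adduct → tetra adduct + released group (k2 = 0.064 L mol⁻¹ h⁻¹, Ea2 = 60.0 kJ mol⁻¹)
    reagent + single product → double product + released group (k3 = 0.036 L mol⁻¹ h⁻¹, Ea3 = 81.0 kJ mol⁻¹)
    reagent + double product → tris adduct + released group (k4 = 0.019 L mol⁻¹ h⁻¹, Ea4 = 59.0 kJ mol⁻¹)
    starting material + reagent → single product + released group (k5 = 0.016 L mol⁻¹ h⁻¹, Ea5 = 64.0 kJ mol⁻¹)
    (constants at 0 °C)

all flasks: starting material 1.0 M; reagent 1.80 M; time 2.5 d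
- winter: temperature −20 °C
- spring: at 0 °C until 30 h, from then on at −20 °C
- dusk: temperature 0 °C

- percent here means starting material units held: one idle adduct counts as two
- what is said of double product includes idle adduct
- constants are those at 0 °C; use the activation energies and enthalpies for any other temperature
- in an amount of double product, one idle adduct counts as one double product

1. which flask leads in amount of double product, in percent of the starting material charged ("all alike" within 1.5 percentage points) (winter / spring / dusk / all alike)
2. how much double product is there at the end, in percent of the starting material charged: winter
3. how much double product is there at the end, in percent of the starting material charged: spring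
4. how much double product is there at the end, in percent of the starting material charged: dusk

Winter can be built up by hand, one process at a time. Take step 5 first, with reagent held at its charge, so that it is pseudo-first-order: its constant at −20 °C, times c(reagent), times the time, gives a = 0.186, the first estimate of the fraction of starting material reacted. Now add step 3, whose number on the same footing is b = 0.232. Single product grows along the run and feeds double product, so double product starts with the square of the time, and 0.5·a·b gives 2.17%, the two-step term.

The rest enters as corrections to that term. Reagent falls by about 0.186 M by the end, so its mean stands at 0.948 of the charge, and the term, being a square, shrinks by that share squared. Starting material and single product are also consumed as double product grows, which takes away a further third of a + b at the reduced exposure. Together the factor is 0.780, so winter comes to 1.69%. Step 4 stays out: starting material at its charge leaves free a share 0.192 of double product, and step 4's number on free double product, 0.0507, is smaller than a + b.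

At 0 °C the same numbers are 1.73 and 3.89, and the term becomes 336%, above the 90.0% that the reagent charge allows at two reagent for each double product. The expansion stops there and gives no number for dusk. Spring runs as dusk until 30 h; after that, a cold hour counts as 0.0597 of a warm hour for step 3. This reckoning therefore commits to 1.69% for winter and puts dusk ahead of spring, with spring near what dusk held at the change.

The forecast named dusk as leader, with 1.7% for winter, 22.2% for spring and 30.2% for dusk, holding that idle adduct shelters double product, while “reagent depletion slows everything”.

Dusk leads with 30.0%, ahead of spring at 21.5% and winter at 1.68%. Winter ends with 90% of its reagent and 17.5% conversion, and its double product is 0.774 of the two-step term of 2.17%. Dusk read at 15 h keeps 76% of its reagent; with that mean, a is 0.380 and b is 0.856, so the term with its consumption correction gives 9.57%, and that flask holds 9.88%.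

(The numbers are those of an exercise; no experiment stands behind them.)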